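Count the charge first: substrate and other conformer together end as target plus isomer of the product, for the midnight run closes at 101% after 8.00 h. So ask how that total divides.

| setting | midnight | summer | flask |
|---|---|---|---|
| substrate | 2 M | 2 M | 2.0 M |
| other conformer | 0.50 M | 1 M | 0.500 M |
| gas | 200 mM (held) | 200 mM (held) | 200 mM (held) |
| remark | the very flask that is asked about, followed so far | run made earlier |  |
| time |  |  | 2.5 d |

- midnight (time / h: target / %, isomer of the product / %): 0.500: 25.0, 37.6; 1.33: 38.4, 59.9; 2.50: 37.3, 62.1; 4.00: 38.9, 60.8; 6.00: 35.5, 60.8; 8.00: 38.4, 63.0
- summer (time / h: target / %, isomer of the product / %): 3.00: 37.1, 64.3; 8.00: 36.1, 63.8; 15.0: 37.2, 64.0; 25.0: 35.8, 62.8; 30.0: 36.5, 61.7; 40.0: 37.1, 64.2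

(scatter of a reading: 1 percentage point)

* share of target in target plus isomer of the product at 2.0 min
* share of target in target plus isomer of the product at 2.5 d

- at the start none of the gas is in solution

Solve two extreme flasks, supposing that substrate gives target and other conformer gives the isomer. With frozen conformers each goes its own way, so once both are used up the share of target equals the substrate's fraction of the charge: 80.0% at midnight, 66.7% in summer. With fast exchange both draw on one equilibrated pool (Curtin–Hammett), so the share ignores the charge. Between them stands the memory, the points of share gained per point of substrate fraction in the charge: one when frozen, zero under fast exchange. Average the readings from 1.33 h on: midnight gives 38.1%, summer 36.6%. So the whole-run memory reads 0.111, loosely, since each reading scatters by 1 percentage point.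

Now let the comparison drift. That memory belongs to a whole run, but 2.0 min is far shorter than 0.500 h, when the midnight run still reads 37.4% of its charge outside the two products. So at 2.0 min the conformers have had less time to exchange than by that first reading, and they should stand nearer their charged mix. My reckoning puts the early share above 38.1%, by an amount I can't reckon from these runs, and the late share near 38.1%.

The forecast says 40% at 2.0 min, choosing to “extrapolate the early kinetic value”, and 37.3% at 2.5 d. Its early figure stands 1.9 points above my floor.

The flask gives 50.6% at 2.0 min and 38.2% at 2.5 d.

    substrate ⇌ other conformer (K = 0.714, k = 0.0856 min⁻¹)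
    substrate + coupling partner → target (k = 0.225 M⁻¹ min⁻¹)
    coupling partner + other conformer → isomer of the product (k = 0.683 M⁻¹ min⁻¹)
    gas ⇌ coupling partner, rate k4*(csat - [coupling partner]) (kL = 0.497 min⁻¹)
    coupling partner → decomposed reagent (k = 0.0335 min⁻¹)

Target and isomer of the product stand level at 1.94% each after 2.30 min. Raising the summer share by the memory times the difference in charge fraction returns 38.1% for this flask, which is the midnight mean itself by construction, so it is no check on the computed 38.2%.

Take the neighbour flask with 1.2 M of other conformer: its substrate fraction is 62.5%, so the memory gives 36.1%. The computed end share there is 36.0%.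

The readings are calculated for substances that don't exist; scatter was added.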